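**Assumption:** the target is the enantiomer encoded by the SMILES, (1S,5S,7R) in bicyclo[3.3.1]nonane numbering, with the C7 geranyl group exo (equatorial on the chair carbocycle); the enol tautomer drawn is one of two equilibrating forms.

## Retrosynthetic overview

1. Target 18 ← hydroxide cleavage of one vinylogous methyl ester and two aryl tosylates in bicycle 17.
2. 17 ← one-flask dearomative annulation of benzophenone 9 with triflate 15: C5–C6 by alkylative dearomatization at the geranyl-bearing carbon, then C1–C8 by capture of a tertiary cation.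
3. 9 ← 5-methoxyresorcinol + protected protocatechuonitrile (Hoesch), then C-geranylation and C-prenylation; the single O-methyl makes the two alkylated ring carbons different.
4. 15 ← Evans deconjugative geranylation of a senecioyl imide (sets C7), reduction, triflation.
5. Ring order: the feedstock arene becomes the trione ring on dearomatization; the second carbocycle (C5–C6–C7–C8–C1–C9) closes last.

## Route

Ring positions in 5, 7 and 9 are benzophenone positions (C1 carries the aroyl group); from 16 on, bicyclic numbering of the target is used.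

Step 1
Reactants: 1 3,4-dihydroxybenzonitrile
Product: 2 4-cyano-1,2-phenylene bis(4-methylbenzenesulfonate)
Conditions: TsCl (2.2 equiv), Et3N, DMAP (cat.), CH2Cl2, 0 °C → rt
Reagents that add atoms: p-toluenesulfonyl chloride, Cc1ccc(cc1)S(Cl)(=O)=O
Why: Sulfonylation of both phenols gives aryl tosylates, a phenol protection that survives HCl, amidine and lithium amide bases and formic acid and is removed by hydroxide at the end.

Step 2
Reactants: 2 4-cyano-1,2-phenylene bis(4-methylbenzenesulfonate); 3 5-methoxyresorcinol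
Product: 5 4-(2,4-dihydroxy-6-methoxybenzoyl)-1,2-phenylene bis(4-methylbenzenesulfonate), via ketiminium chloride 4 (not isolated)
Conditions: ZnCl2, HCl (g), Et2O, 0 °C; then H2O, 100 °C
Reagents that add atoms: water, O
Why: Houben–Hoesch acylation, in which the acid-activated electron-poor nitrile attacks the phloroglucinol ether para to a hydroxyl (two equivalent sites, expected to be favoured over the single site between the hydroxyls, the minor 2,6-dihydroxy-4-methoxy isomer being removed by chromatography) and the ketiminium salt is hydrolysed to the ketone.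

Step 3
Reactants: 5 4-(2,4-dihydroxy-6-methoxybenzoyl)-1,2-phenylene bis(4-methylbenzenesulfonate); 6 geranyl bromide
Product: 7 4-{3-[(2E)-3,7-dimethylocta-2,6-dienyl]-2,4-dihydroxy-6-methoxybenzoyl}-1,2-phenylene bis(4-methylbenzenesulfonate)
Conditions: DBU (1.1 equiv), THF, 0 °C → rt
Reagents that add atoms: none
Why: Phenolate C-allylation in which C3, ortho to both free hydroxyls, is the most nucleophilic ring carbon (the known 3-prenylation pattern of 2,4-dihydroxy-6-alkoxyaryl ketones), the E alkene coming unchanged from the bromide.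

Step 4
Reactants: 7 the 3-geranyl benzophenone; 8 prenyl bromide
Product: 9 4-{3-[(2E)-3,7-dimethylocta-2,6-dienyl]-2,4-dihydroxy-6-methoxy-5-(3-methylbut-2-enyl)benzoyl}-1,2-phenylene bis(4-methylbenzenesulfonate)
Conditions: DBU (1.1 equiv), THF, 0 °C → rt
Reagents that add atoms: none
Why: Second phenolate C-allylation, in which with one equivalent of base the only unsubstituted ring carbon (C5, ortho to the 4-hydroxyl) reacts with rearomatization faster than the substituted C3 can be dearomatized.

Step 5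
Reactants: 10 (S)-4-benzyl-1,3-oxazolidin-2-one; 11 3-methylbut-2-enoyl chloride
Product: 12 (S)-4-benzyl-3-(3-methylbut-2-enoyl)-1,3-oxazolidin-2-one
Conditions: n-BuLi, THF, −78 °C; then 11, −78 → 0 °C
Reagents that add atoms: none
Why: N-acylation of the lithiated Evans oxazolidinone by the acid chloride.

Step 6
Reactants: 12 (S)-4-benzyl-3-(3-methylbut-2-enoyl)-1,3-oxazolidin-2-one; 6 geranyl bromide
Product: 13 (S)-4-benzyl-3-[(2S,4E)-5,9-dimethyl-2-(prop-1-en-2-yl)deca-4,8-dienoyl]-1,3-oxazolidin-2-one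
Conditions: NaHMDS, THF, −78 °C; then 6, −78 → −40 °C
Reagents that add atoms: none
Why: Evans asymmetric alkylation in its deconjugative form, where the chelated Z sodium dienolate is geranylated at the α-carbon on the face opposite the benzyl group, which sets the future C7 and leaves the isopropenyl group that becomes C8.

Step 7
Reactants: 13 the alkylated imide
Product: 14 (2S,4E)-5,9-dimethyl-2-(prop-1-en-2-yl)deca-4,8-dien-1-ol
Conditions: LiBH4, MeOH (1 equiv), Et2O, 0 °C
Reagents that add atoms: none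
Why: Reductive cleavage of the imide gives the primary alcohol without touching the alkenes or the stereocentre and returns the auxiliary.

Step 8
Reactants: 14 (2S,4E)-5,9-dimethyl-2-(prop-1-en-2-yl)deca-4,8-dien-1-ol
Product: 15 (2S,4E)-5,9-dimethyl-2-(prop-1-en-2-yl)deca-4,8-dienyl trifluoromethanesulfonate
Conditions: Tf2O, 2,6-lutidine, CH2Cl2, −78 °C; cold silica plug, used at once
Reagents that add atoms: trifluoromethanesulfonic anhydride, O=S(=O)(OS(=O)(=O)C(F)(F)F)C(F)(F)F
Why: Low-temperature triflation gives the only leaving group reactive enough for C-alkylation of a fully substituted phenolate carbon by this β-branched primary centre.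

Step 9
Reactants: 9 the 3-geranyl-5-prenyl benzophenone; 15 the (2S) triflate
Product: 17 bicyclic methyl enol ether bis-tosylate (4-{[2-methoxy-8,8-dimethyl-1-(3-methylbut-2-enyl)-5,7-bis((2E)-3,7-dimethylocta-2,6-dienyl)-4,9-dioxobicyclo[3.3.1]non-2-en-3-yl]carbonyl}-1,2-phenylene bis(4-methylbenzenesulfonate); C1, C5 and C7 arranged as in the target), via dearomatized dienone 16 (not isolated)
Conditions: LiHMDS (2.1 equiv), THF, −78 → 0 °C; then evaporate, HCO2H, 23 °C
Reagents that add atoms: none
Why: Proposed new method: the dilithium phenolate of 9 is C-alkylated by the primary triflate at C3, the only ring carbon flanked by two oxyanions (the O-methyl makes the prenyl-bearing C5 the poorer nucleophile), and after the solvent switch formic acid protonates the isopropenyl group to the tertiary C8 cation, which the prenyl-bearing methoxy-enone carbon captures through a chair transition state with the C7 geranyl equatorial, so that C1 follows from C5 and C7 ends exo while the capped enol cannot add to the prenyl or geranyl alkenes; C5 itself forms without facial control, so about half of the alkylation product is the C5 epimer, which cannot use this chair and is removed by chromatography after the cyclization; the closest known reaction types are the alkylative dearomatization of acylphloroglucinol polyanions with alkyl triflates and the formic acid cation–enol cyclization of dearomatized acylphloroglucinols.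

Step 10
Reactants: 17 bicyclic methyl enol ether bis-tosylate
Product: 18 (1S,5S,7R)-3-(3,4-dihydroxybenzoyl)-4-hydroxy-8,8-dimethyl-1-(3-methylbut-2-enyl)-5,7-bis[(2E)-3,7-dimethylocta-2,6-dienyl]bicyclo[3.3.1]non-3-ene-2,9-dione (target)
Conditions: LiOH, dioxane/H2O (degassed), 90 °C; then aq. HCl
Reagents that add atoms: lithium hydroxide, [Li+].[OH-]
Why: Hydroxide cleaves the vinylogous methyl ester by addition–elimination at C2 and both aryl tosylates by attack at sulfur (base hydrolysis as used for O-methyl bicyclic triones), the resulting enolate and phenolates shield the trione and alkenes, and no stereocentre is enolizable.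

## Compound list

1 | 3,4-dihydroxybenzonitrile | N#Cc1ccc(O)c(O)c1 | starting material
2 | 4-cyano-1,2-phenylene bis(4-methylbenzenesulfonate) | N#Cc1ccc(OS(=O)(=O)c2ccc(C)cc2)c(OS(=O)(=O)c2ccc(C)cc2)c1 | intermediate
3 | 5-methoxyresorcinol (5-methoxybenzene-1,3-diol) | COc1cc(O)cc(O)c1 | starting material
4 | (2,4-dihydroxy-6-methoxyphenyl)[3,4-bis(tosyloxy)phenyl]methaniminium chloride | COc1cc(O)cc(O)c1C(=[NH2+])c1ccc(OS(=O)(=O)c2ccc(C)cc2)c(OS(=O)(=O)c2ccc(C)cc2)c1.[Cl-] | intermediate
5 | 4-(2,4-dihydroxy-6-methoxybenzoyl)-1,2-phenylene bis(4-methylbenzenesulfonate) | COc1cc(O)cc(O)c1C(=O)c1ccc(OS(=O)(=O)c2ccc(C)cc2)c(OS(=O)(=O)c2ccc(C)cc2)c1 | intermediate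
6 | geranyl bromide, (2E)-1-bromo-3,7-dimethylocta-2,6-diene | CC(C)=CCC/C(C)=C/CBr | starting material
7 | 4-{3-[(2E)-3,7-dimethylocta-2,6-dienyl]-2,4-dihydroxy-6-methoxybenzoyl}-1,2-phenylene bis(4-methylbenzenesulfonate) | COc1cc(O)c(C/C=C(\C)CCC=C(C)C)c(O)c1C(=O)c1ccc(OS(=O)(=O)c2ccc(C)cc2)c(OS(=O)(=O)c2ccc(C)cc2)c1 | intermediate
8 | prenyl bromide, 1-bromo-3-methylbut-2-ene | CC(C)=CCBr | starting material
9 | 4-{3-[(2E)-3,7-dimethylocta-2,6-dienyl]-2,4-dihydroxy-6-methoxy-5-(3-methylbut-2-enyl)benzoyl}-1,2-phenylene bis(4-methylbenzenesulfonate) | COc1c(CC=C(C)C)c(O)c(C/C=C(\C)CCC=C(C)C)c(O)c1C(=O)c1ccc(OS(=O)(=O)c2ccc(C)cc2)c(OS(=O)(=O)c2ccc(C)cc2)c1 | intermediate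
10 | (S)-4-benzyl-1,3-oxazolidin-2-one | O=C1OC[C@H](Cc2ccccc2)N1 | starting material
11 | 3-methylbut-2-enoyl chloride | CC(C)=CC(Cl)=O | starting material
12 | (S)-4-benzyl-3-(3-methylbut-2-enoyl)-1,3-oxazolidin-2-one | O=C1OC[C@H](Cc2ccccc2)N1C(=O)C=C(C)C | intermediate
13 | (S)-4-benzyl-3-[(2S,4E)-5,9-dimethyl-2-(prop-1-en-2-yl)deca-4,8-dienoyl]-1,3-oxazolidin-2-one | O=C1OC[C@H](Cc2ccccc2)N1C(=O)[C@@H](C/C=C(\C)CCC=C(C)C)C(C)=C | intermediate
14 | (2S,4E)-5,9-dimethyl-2-(prop-1-en-2-yl)deca-4,8-dien-1-ol | CC(C)=CCC/C(C)=C/C[C@@H](C(C)=C)CO | intermediate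
15 | (2S,4E)-5,9-dimethyl-2-(prop-1-en-2-yl)deca-4,8-dienyl trifluoromethanesulfonate | CC(C)=CCC/C(C)=C/C[C@@H](C(C)=C)COS(=O)(=O)C(F)(F)F | intermediate
16 | dearomatized dienone: cyclohexa-2,4-dien-1-one with C2 prenyl, C3 OMe, C4 3,4-bis(tosyloxy)benzoyl, C5 OH, and at C6 (S) geranyl plus the 5,9-dimethyl-2-(prop-1-en-2-yl)deca-4,8-dienyl chain (stereocentre unchanged from 14, CIP label now R) | CC(C)=CCC/C(C)=C/C[C@@H](C(C)=C)C[C@]1(C/C=C(\C)CCC=C(C)C)C(=O)C(CC=C(C)C)=C(OC)C(C(=O)c2ccc(OS(=O)(=O)c3ccc(C)cc3)c(OS(=O)(=O)c3ccc(C)cc3)c2)=C1O | intermediate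
17 | 4-{[2-methoxy-8,8-dimethyl-1-(3-methylbut-2-enyl)-5,7-bis((2E)-3,7-dimethylocta-2,6-dienyl)-4,9-dioxobicyclo[3.3.1]non-2-en-3-yl]carbonyl}-1,2-phenylene bis(4-methylbenzenesulfonate), C1/C5/C7 arranged as in 18, C7 geranyl exo | CC(C)=CCC/C(C)=C/C[C@@H]1C[C@]2(C/C=C(\C)CCC=C(C)C)C(=O)[C@@](CC=C(C)C)(C(OC)=C(C(=O)c3ccc(OS(=O)(=O)c4ccc(C)cc4)c(OS(=O)(=O)c4ccc(C)cc4)c3)C2=O)C1(C)C | intermediate
18 | (1S,5S,7R)-3-(3,4-dihydroxybenzoyl)-4-hydroxy-8,8-dimethyl-1-(3-methylbut-2-enyl)-5,7-bis[(2E)-3,7-dimethylocta-2,6-dienyl]bicyclo[3.3.1]non-3-ene-2,9-dione | CC(C)=CCC/C(C)=C/C[C@@H]1C[C@]2(C/C=C(\C)CCC=C(C)C)C(=O)[C@@](CC=C(C)C)(C(=O)C(C(=O)c3ccc(O)c(O)c3)=C2O)C1(C)C | target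

## Step count and risks

Total step count: 10. Longest linear sequence: 6 steps (1, 2, 3, 4, 9, 10; the electrophile branch 5, 6, 7, 8, 9, 10 is equally long).

**Step 9 (most likely to fail).** The β-branched triflate may O-alkylate or react sluggishly. The new quaternary carbon forms with no facial control, so at best half of the material enters the productive cyclization. Formic acid may also attack the geranyl alkenes. The fallback exchanges the roles of the two electrophiles and lets a catalyst set the quaternary centre. It sets out from 5 (using 15) and comes back at 16. The dilithium salt of 5 (LiHMDS, THF) is C-alkylated by 15 at its free C3 to give the aromatic C3-alkylated benzophenone F1. DBU and 8 then put the prenyl group on C5 to give the prenylated C3-alkylated benzophenone F2. F2 is dearomatized by geranylation at the side-chain-bearing C3 with geranyl acetate, DBU, Pd2(dba)3 and a chiral Trost-type bisphosphine (allylic alkylation by zerovalent palladium), with the ligand enantiomer chosen to attack the face that gives 16. 16 is then isolated and closed with HCO2H to 17 as in step 9.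

**Step 4.** The most nucleophilic carbon of 7 is the already substituted C3, so dearomatizing gem-dialkylation and O-prenylation can compete with attack at C5. The fallback replaces phenolate alkylation by a sigmatropic delivery. It sets out from 7 and comes back at 9. The non-chelated 4-hydroxyl is alkylated with 3-chloro-3-methylbut-1-yne (CuCl2 cat., DBU, MeCN, 0 °C) to give the aryl 1,1-dimethylpropargyl ether F3. Semi-hydrogenation (H2, Pd/CaCO3 poisoned with Pb(OAc)2, quinoline) gives the aryl 1,1-dimethylallyl ether F4. Heating (toluene, 110 °C) effects the aromatic Claisen rearrangement; shift to the substituted C3 is reversible, so the prenyl group ends on the only free ortho carbon, C5, giving 9.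

**Step 2.** The Hoesch reaction on the unsymmetrical ether may favour the wrong site or give an inseparable mixture. The fallback acylates a symmetric arene and differentiates the oxygens afterwards. It sets out from 2 and comes back at 5. Hoesch reaction of 2 with commercial phloroglucinol (ZnCl2, HCl, Et2O; then hot water), which can give only one ketone, leads through the symmetric ketiminium chloride F5 to the trihydroxybenzophenone F6. Chloromethyl methyl ether (2.2 equiv) with i-Pr2NEt protects the para and one ortho hydroxyl and leaves the hydrogen-bonded one, giving the bis-MOM ether F7. MeI/K2CO3 in refluxing acetone methylates the chelated hydroxyl to give the methylated bis-MOM ether F8. HCl in MeOH at 40 °C removes both MOM groups to give 5.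

## Further compounds

F1 | step 9 | 4-{2,4-dihydroxy-6-methoxy-3-[(2R,4E)-5,9-dimethyl-2-(prop-1-en-2-yl)deca-4,8-dienyl]benzoyl}-1,2-phenylene bis(4-methylbenzenesulfonate) | CC(C)=CCC/C(C)=C/C[C@@H](C(C)=C)Cc1c(O)cc(OC)c(C(=O)c2ccc(OS(=O)(=O)c3ccc(C)cc3)c(OS(=O)(=O)c3ccc(C)cc3)c2)c1O
F2 | step 9 | 4-{2,4-dihydroxy-6-methoxy-5-(3-methylbut-2-enyl)-3-[(2R,4E)-5,9-dimethyl-2-(prop-1-en-2-yl)deca-4,8-dienyl]benzoyl}-1,2-phenylene bis(4-methylbenzenesulfonate) | CC(C)=CCC/C(C)=C/C[C@@H](C(C)=C)Cc1c(O)c(CC=C(C)C)c(OC)c(C(=O)c2ccc(OS(=O)(=O)c3ccc(C)cc3)c(OS(=O)(=O)c3ccc(C)cc3)c2)c1O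
F3 | step 4 | 4-{3-[(2E)-3,7-dimethylocta-2,6-dienyl]-2-hydroxy-6-methoxy-4-(2-methylbut-3-yn-2-yloxy)benzoyl}-1,2-phenylene bis(4-methylbenzenesulfonate) | COc1cc(OC(C)(C)C#C)c(C/C=C(\C)CCC=C(C)C)c(O)c1C(=O)c1ccc(OS(=O)(=O)c2ccc(C)cc2)c(OS(=O)(=O)c2ccc(C)cc2)c1
F4 | step 4 | 4-{3-[(2E)-3,7-dimethylocta-2,6-dienyl]-2-hydroxy-6-methoxy-4-(2-methylbut-3-en-2-yloxy)benzoyl}-1,2-phenylene bis(4-methylbenzenesulfonate) | COc1cc(OC(C)(C)C=C)c(C/C=C(\C)CCC=C(C)C)c(O)c1C(=O)c1ccc(OS(=O)(=O)c2ccc(C)cc2)c(OS(=O)(=O)c2ccc(C)cc2)c1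
F5 | step 2 | (2,4,6-trihydroxyphenyl)[3,4-bis(tosyloxy)phenyl]methaniminium chloride | Oc1cc(O)c(C(=[NH2+])c2ccc(OS(=O)(=O)c3ccc(C)cc3)c(OS(=O)(=O)c3ccc(C)cc3)c2)c(O)c1.[Cl-]
F6 | step 2 | 4-(2,4,6-trihydroxybenzoyl)-1,2-phenylene bis(4-methylbenzenesulfonate) | Oc1cc(O)c(C(=O)c2ccc(OS(=O)(=O)c3ccc(C)cc3)c(OS(=O)(=O)c3ccc(C)cc3)c2)c(O)c1
F7 | step 2 | 4-[2-hydroxy-4,6-bis(methoxymethoxy)benzoyl]-1,2-phenylene bis(4-methylbenzenesulfonate) | COCOc1cc(O)c(C(=O)c2ccc(OS(=O)(=O)c3ccc(C)cc3)c(OS(=O)(=O)c3ccc(C)cc3)c2)c(OCOC)c1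
F8 | step 2 | 4-[2-methoxy-4,6-bis(methoxymethoxy)benzoyl]-1,2-phenylene bis(4-methylbenzenesulfonate) | COCOc1cc(OC)c(C(=O)c2ccc(OS(=O)(=O)c3ccc(C)cc3)c(OS(=O)(=O)c3ccc(C)cc3)c2)c(OCOC)c1
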